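To whoever took over my bench: I left two flasks, alpha and eta, each charged with solid substrate that dissolves to starting material, and I wanted the cheapest reckoning of how the reacted part would split.

| flask | solid substrate | temperature | remark | time |
|---|---|---|---|---|
| ochre | 0.19 M | −25 °C | run made earlier |  |
| green | 0.23 M | 0 °C | run made earlier |  |
| blue | 0.45 M | −25 °C | run made earlier |  |
| alpha | 0.15 M | 20 °C |  | 50 min |
| eta | 0.41 M | −20 °C |  | 50 min |

| run | time / min | ring / % | open dimer / % |
|---|---|---|---|
| ochre | 2.00 | 1.2 | 0 |
| ochre | 6.00 | 4.9 | 0 |
| ochre | 12.0 | 15.0 | 1.2 |
| ochre | 20.0 | 31.2 | 4.0 |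
| ochre | 25.0 | 41.4 | 7.1 |
| green | 0.667 | 0.3 | 0.1 |
| green | 1.33 | 2.7 | 0 |
| green | 3.00 | 5.9 | 0 |
| green | 4.00 | 9.7 | 0.5 |
| green | 10.0 | 25.9 | 0.5 |
| blue | 2.00 | 0 | 0.1 |
| blue | 4.00 | 0.8 | 0.3 |
| blue | 8.00 | 2.9 | 0.7 |
| blue | 12.0 | 6.2 | 0.6 |
| blue | 25.0 | 17.5 | 2.4 |

(scatter of a reading: 0.5 percentage points)

- in percentages every species weighs as the solid substrate in it: one open dimer counts as two
- as a solid, counted per litre of solution: solid substrate
- the earlier runs were read with a standard deviation of 0.5 percentage points
- on the list of suspects stand: solid substrate <-> starting material; starting material -> ring; 2 starting material -> open dimer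
- at the start none of the solid substrate is in solution
- what has only dissolved of solid substrate counts as not reacted

1. which of the two ends with the higher share of ring in all that became ring or open dimer ("neither" if they lie within 2 percentage points) (alpha / eta / neither)
2. share of ring in all that became ring or open dimer, alpha
3. share of ring in all that became ring or open dimer, eta

I followed one molecule of starting material to its fork: ring, or open dimer with a partner. My measure was the fork odds, open dimer over ring as fractions of the charge (a selectivity, inverted): 0.171 at ochre's last reading. Blue, at the same temperature with more charged, read 0.137. Green, at 0 °C, read 0.0193, but its open dimer reading equalled the scatter of 0.5 percentage points, so this is rough. From ochre to green, which differ in charge and reading time as well as temperature, the odds fell by a factor of 8.88, a bigger change than from ochre to blue, so don't touch the baths.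

I spread that factor evenly over the degrees on a logarithmic scale. Eta got odds of 0.111, a ring share of 90.0%. Alpha got 0.00336, a ring share of 99.7%, so I expected alpha higher.

The forecast reckoned from the dissolved level, “The ring forms first-order from dissolved material, and the open dimer is second-order in it”, and named alpha, with 99% (96.5% to 100%) for alpha and 88% (82% to 93%) for eta, both lower than my shares .

Alpha gave 99.9% and eta 90.9%, so alpha ended higher, against my 99.7% and 90.0%.

    solid substrate ⇌ starting material, rate k1*(cs1 - [starting material]) while solid is left; crystals form when [starting material] > cs1 (solubility = 0.210 M, k = 0.0316 /min)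
    starting material → ring (k = 0.168 /min, Ea = 65.0 kJ/mol)
    2 starting material → open dimer (k = 0.290 /M/min, Ea = 48.0 kJ/mol)
    (constants at −20 °C)

For a flask like eta kept at −45 °C, the same reckoning gives odds of 0.984 and a ring share of 50.4%. That flask held 6.40% ring and 5.78% open dimer at 50.0 min, a ring share of 52.6%.

The earlier runs and the new flask stem from a simulated flask for an exercise, and the scatter is random.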